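**Retrosynthetic overview**
1. Target 27 ⇐ ring A alkene 24: both ring A C–O bonds (C4–OAc, C3–OH) come from one Woodward cis-hydroxyacetoxylation in the last step.
2. 24 ⇐ N-silyl hydrazone 22 of norbornenone 21: the C10–OAc bond is made by acetate capture of a cation, and this same event closes the cyclopropane (last carbocycle formed).
3. 21 ⇐ ketone 17: exo hydroxymethylation of the enolate sets quaternary C6; the C3 oxygen is a removable control element, eliminated to the C3=C4 alkene.
4. 17 ⇐ nitroalkene 15: one intramolecular Diels–Alder reaction forms ring A and the bicyclo[2.2.1]heptene together; a Nef reaction unveils the ketone.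
5. 15 ⇐ 3-methylcyclopent-2-enone 1 + isobutyronitrile 2 + bromoacetal 5 + MeNO2. Ring order: cyclopentadiene, then ring A with the norbornene, then the cyclopropane.

Assumption: the given SMILES is taken as the absolute configuration; locants follow tricyclo[6.2.1.0^{1,6}]undecane (C1 = ring-fusion carbon next to CMe2, C6 = the other ring-fusion carbon, C11 = CH2 bridge, ring A = C1–C6); anions of numbered compounds (enolate, nitronate) get no number of their own.

**Step 1**
Reactants: 1 3-methylcyclopent-2-en-1-one; 2 2-methylpropanenitrile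
Product: 4 2-methyl-2-(3-methylcyclopenta-1,3-dien-1-yl)propanenitrile, via hydroxy nitrile 3 (not isolated)
Conditions: 2, LiN(iPr)2, THF, −78 °C; then 1, −78 °C; then 2 M HCl, 0 °C to rt
Reagents that add atoms: none
Why: 1,2-addition of the lithiated nitrile to the enone (the β-methyl group disfavours conjugate addition) and acid-catalysed dehydration of the tertiary allylic alcohol give the 1,3-disubstituted cyclopentadiene, whose tautomers interconvert by 1,5-H shifts; no stereocentre.

**Step 2**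
Reactants: 4 2-methyl-2-(3-methylcyclopenta-1,3-dien-1-yl)propanenitrile; 5 2-(2-bromoethyl)-1,3-dioxane
Product: 8 1-(1,3-dioxan-2-yl)-4-methyl-4-(3-methylcyclopenta-1,3-dien-1-yl)pentan-3-one, via Grignard reagent 6 (not isolated), via ketimine 7 (not isolated)
Conditions: 5, Mg, THF, 30 °C; then 4 (6 used at 2.5 equiv), CuBr (5 mol%), THF, 50 °C; then AcOH/NaOAc buffer (pH 4.5), H2O, rt
Reagents that add atoms: water, O
Why: Grignard addition to a nitrile (CuBr-catalysed for the α-quaternary nitrile) stops at the metallo-ketimine; the first equivalent only deprotonates the cyclopentadiene, which is returned on work-up, and buffered hydrolysis cleaves the ketimine but not the dioxane.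

**Step 3**
Reactants: 8 1-(1,3-dioxan-2-yl)-4-methyl-4-(3-methylcyclopenta-1,3-dien-1-yl)pentan-3-one
Product: 9 (3R)-1-(1,3-dioxan-2-yl)-4-methyl-4-(3-methylcyclopenta-1,3-dien-1-yl)pentan-3-ol
Conditions: (S)-1-methyl-3,3-diphenyltetrahydro-1H,3H-pyrrolo[1,2-c][1,3,2]oxazaborole ((S)-Me-CBS, 10 mol%), catecholborane, toluene, −78 to −40 °C; then MeOH, 1 M NaOH
Reagents that add atoms: none
Why: Corey–Bakshi–Shibata reduction: the tert-alkyl group is the large and the CH2 chain the small substituent, so the (S)-catalyst gives the (R)-carbinol (as for pinacolone), and catecholborane at low temperature leaves diene and acetal untouched; this stereocentre steers the cycloaddition and is removed later.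

**Step 4**
Reactants: 9 (3R)-1-(1,3-dioxan-2-yl)-4-methyl-4-(3-methylcyclopenta-1,3-dien-1-yl)pentan-3-ol
Product: 12 (4R)-5-methyl-5-(3-methylcyclopenta-1,3-dien-1-yl)-4-(triethylsilyloxy)hexanal, via silyl ether acetal 10 (not isolated), via lutidinium salt 11 (not isolated)
Conditions: Et3SiOTf (3.5 equiv), 2,6-lutidine (5 equiv), CH2Cl2, −20 to 0 °C; then H2O
Reagents that add atoms: triethylsilyl trifluoromethanesulfonate, CC[Si](CC)(CC)OS(=O)(=O)C(F)(F)F; water, O
Why: Silyl triflate/lutidine acetal cleavage: Et3SiOTf silylates the hindered alcohol, then ionises the dioxane to an oxocarbenium ion that 2,6-lutidine traps as a pyridinium salt, which water hydrolyses to the aldehyde, so silyl ether and diene never meet aqueous acid.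

**Step 5**
Reactants: 12 (4R)-5-methyl-5-(3-methylcyclopenta-1,3-dien-1-yl)-4-(triethylsilyloxy)hexanal
Product: 16 triethyl{[(3R)-2,2,9-trimethyl-7-nitrotricyclo[6.2.1.0^{1,6}]undec-9-en-3-yl]oxy}silane (C5 exo at C6; nitro endo; silyloxy cis to C10), via nitro alcohol 13 (not isolated), via nitro mesylate 14 (not isolated), via nitroalkene 15 (not isolated)
Conditions: MeNO2, Et3N (20 mol%), THF, 0 °C to rt; then MsCl, Et3N, CH2Cl2, −20 °C; then toluene (0.01 M), 60 °C
Reagents that add atoms: nitromethane, C[N+](=O)[O-]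
Why: Henry addition, mesylate elimination to the (E)-nitroalkene and intramolecular Diels–Alder reaction of the 1-substituted cyclopentadiene tautomer (Curtin–Hammett over the 1,5-H-shift isomers); the four-atom tether closes ring A with C5 exo and nitro endo, and the chair-like tether with equatorial silyloxy group selects one diene face, which sets C1 and C8 (the whole cage) in the absolute sense of the target.

**Step 6**
Reactants: 16 nitro cycloadduct
Product: 17 (3R)-2,2,9-trimethyl-3-(triethylsilyloxy)tricyclo[6.2.1.0^{1,6}]undec-9-en-7-one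
Conditions: NaOMe, MeOH, 0 °C; then TiCl3, NH4OAc, H2O (pH 5), rt
Reagents that add atoms: water, O
Why: Nef reaction in its TiCl3 variant: the nitronate is reduced to the imine and hydrolysed at pH 5, which spares the strained alkene and the silyl ether; any epimerisation at C6 is irrelevant because that centre is rebuilt in step 7.

**Step 7**
Reactants: 17 (3R)-2,2,9-trimethyl-3-(triethylsilyloxy)tricyclo[6.2.1.0^{1,6}]undec-9-en-7-one
Product: 20 [(3R)-3-hydroxy-2,2,9-trimethyl-7-oxotricyclo[6.2.1.0^{1,6}]undec-9-en-6-yl]methyl acetate (CH2OAc exo), via hydroxymethyl ketone 18 (not isolated), via acetoxymethyl silyl ether 19 (not isolated)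
Conditions: LiN(iPr)2, THF, −78 to −20 °C; CH2O (gas), −78 °C; Ac2O, −78 to 0 °C; then 1 M HCl, THF, rt
Reagents that add atoms: formaldehyde, C=O; acetic anhydride, CC(=O)OC(C)=O
Why: Aldol reaction of the norbornenone enolate with formaldehyde from the exo face (syn to the C11 bridge, as in exo-alkylations of bicyclo[2.2.1]heptan-2-one enolates) sets quaternary C6 with CH2O exo and pushes ring carbon C5 endo; Ac2O traps the alkoxide before retro-aldol and the acidic work-up removes the triethylsilyl group.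

**Step 8**
Reactants: 20 [(3R)-3-hydroxy-2,2,9-trimethyl-7-oxotricyclo[6.2.1.0^{1,6}]undec-9-en-6-yl]methyl acetate
Product: 21 (2,2,9-trimethyl-7-oxotricyclo[6.2.1.0^{1,6}]undeca-3,9-dien-6-yl)methyl acetate
Conditions: Ph2S[OC(CF3)2Ph]2 (Martin sulfurane), CH2Cl2, 0 °C to rt
Reagents that add atoms: none
Why: Martin sulfurane dehydration: after step 7 ring A has flipped, so the C3 hydroxyl is axial and anti-periplanar to the axial C4–H, allowing an E2-type elimination to the C3=C4 alkene without the Wagner–Meerwein shift that ionising conditions would cause at this neopentyl centre.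

**Step 9**
Reactants: 21 (2,2,9-trimethyl-7-oxotricyclo[6.2.1.0^{1,6}]undeca-3,9-dien-6-yl)methyl acetate
Product: 22 {7-[(tert-butyldimethylsilyl)hydrazinylidene]-2,2,9-trimethyltricyclo[6.2.1.0^{1,6}]undeca-3,9-dien-6-yl}methyl acetate
Conditions: TBSNHNHTBS (1.2 equiv), Sc(OTf)3 (1 mol%), CHCl3, 55 °C
Reagents that add atoms: 1,2-bis(tert-butyldimethylsilyl)hydrazine, CC(C)(C)[Si](C)(C)NN[Si](C)(C)C(C)(C)C
Why: Lewis acid-catalysed hydrazone formation with the bis-silyl hydrazine works under neutral conditions even for hindered ketones and leaves the acetate intact; no stereocentre is affected.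

**Step 10**
Reactants: 22 N-silyl hydrazone
Product: 24 (10-acetoxy-2,2,9-trimethyltetracyclo[6.2.1.0^{1,6}.0^{7,9}]undec-3-en-6-yl)methyl acetate (both CH2OAc at C6 and OAc at C10 point toward C11), via diazoalkane 23 (not isolated)
Conditions: PhIF2 (1.2 equiv), 2-chloropyridine, CH2Cl2, −78 °C; then AcOH (5 equiv), −78 to 0 °C
Reagents that add atoms: acetic acid, CC(=O)O
Why: Proposed new method: oxidation of the N-silyl hydrazone gives the diazoalkane, which AcOH protonates to a 5-norbornen-2-yl diazonium acetate ion pair; with C6 quaternary and C8 a bridgehead there is no β-hydrogen, so loss of N2 is assisted by the C9=C10 π bond from the endo side (homoallyl to cyclopropylcarbinyl, as in solvolysis of 5-norbornen-2-yl sulfonates and the i-steroid rearrangement), closing the C7–C9 cyclopropane, and acetate captures the nortricyclyl cation at C10 on the open face toward C11 (anti to the new bond; the other face is blocked by C5), so the C10–O bond, its stereocentre and the cage arise in one event; the closest known reaction type is esterification of carboxylic acids by diazoalkanes made in situ from N-silyl hydrazones and PhIF2, which has not been used to trigger a skeletal closure with remote C–O bond formation.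

**Step 11**
Reactants: 24 cage diacetate alkene
Product: 27 (4,10-diacetoxy-3-hydroxy-2,2,9-trimethyltetracyclo[6.2.1.0^{1,6}.0^{7,9}]undecan-6-yl)methyl acetate (CNP0197219.1), via iodo acetate 25 (not isolated), via acetoxonium ion 26 (not isolated)
Conditions: I2 (1.05 equiv), AgOAc (2.2 equiv), AcOH, rt; then AcOH/H2O (96:4), 90 °C
Reagents that add atoms: AgOAc, [Ag+].CC(=O)[O-]; water, O
Why: Woodward cis-hydroxylation: iodonium formation is reversible and only the iodonium on the face syn to C10 can be opened trans-diaxially by acetate at the unhindered C4 (Fürst–Plattner rule); the C4 acetate then displaces the AgOAc-activated C3 iodide with inversion to the cis-fused acetoxonium ion on the face of the CH2OAc group, and water opens it to the axial C4 acetate and equatorial C3 alcohol, which sets both ring A stereocentres and the hydroxyl/acetate pattern of the target.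

**Compound list**
1 | 3-methylcyclopent-2-en-1-one | CC1=CC(=O)CC1 | starting material
2 | 2-methylpropanenitrile (isobutyronitrile) | CC(C)C#N | starting material
3 | 2-(1-hydroxy-3-methylcyclopent-2-en-1-yl)-2-methylpropanenitrile (racemic) | CC1=CC(O)(CC1)C(C)(C)C#N | intermediate
4 | 2-methyl-2-(3-methylcyclopenta-1,3-dien-1-yl)propanenitrile (tautomers equilibrate) | N#CC(C)(C)C1=CC(C)=CC1 | intermediate
5 | 2-(2-bromoethyl)-1,3-dioxane | BrCCC1OCCCO1 | starting material
6 | [2-(1,3-dioxan-2-yl)ethyl]magnesium bromide | Br[Mg]CCC1OCCCO1 | intermediate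
7 | 1-(1,3-dioxan-2-yl)-4-methyl-4-(3-methylcyclopenta-1,3-dien-1-yl)pentan-3-imine (N–H form after quench) | N=C(CCC1OCCCO1)C(C)(C)C1=CC(C)=CC1 | intermediate
8 | 1-(1,3-dioxan-2-yl)-4-methyl-4-(3-methylcyclopenta-1,3-dien-1-yl)pentan-3-one | O=C(CCC1OCCCO1)C(C)(C)C1=CC(C)=CC1 | intermediate
9 | (3R)-1-(1,3-dioxan-2-yl)-4-methyl-4-(3-methylcyclopenta-1,3-dien-1-yl)pentan-3-ol | O1CCCOC1CC[C@@H](O)C(C)(C)C1=CC(C)=CC1 | intermediate
10 | triethylsilyl ether of 9 | O1CCCOC1CC[C@@H](O[Si](CC)(CC)CC)C(C)(C)C1=CC(C)=CC1 | intermediate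
11 | N-(1-alkoxyalkyl)-2,6-lutidinium triflate from 10 (epimers at the N,O-carbon) | CC[Si](CC)(CC)OCCCOC(CC[C@@H](O[Si](CC)(CC)CC)C(C)(C)C1=CC(C)=CC1)[n+]1c(C)cccc1C.[O-]S(=O)(=O)C(F)(F)F | intermediate
12 | (4R)-5-methyl-5-(3-methylcyclopenta-1,3-dien-1-yl)-4-(triethylsilyloxy)hexanal | O=CCC[C@@H](O[Si](CC)(CC)CC)C(C)(C)C1=CC(C)=CC1 | intermediate
13 | (5R)-6-methyl-6-(3-methylcyclopenta-1,3-dien-1-yl)-1-nitro-5-(triethylsilyloxy)heptan-2-ol (both C2 epimers) | [O-][N+](=O)CC(O)CC[C@@H](O[Si](CC)(CC)CC)C(C)(C)C1=CC(C)=CC1 | intermediate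
14 | methanesulfonate of 13 | [O-][N+](=O)CC(OS(C)(=O)=O)CC[C@@H](O[Si](CC)(CC)CC)C(C)(C)C1=CC(C)=CC1 | intermediate
15 | triethyl{[(3R,6E)-2-methyl-2-(3-methylcyclopenta-1,3-dien-1-yl)-7-nitrohept-6-en-3-yl]oxy}silane | [O-][N+](=O)/C=C/CC[C@@H](O[Si](CC)(CC)CC)C(C)(C)C1=CC(C)=CC1 | intermediate
16 | triethyl{[(3R)-2,2,9-trimethyl-7-nitrotricyclo[6.2.1.0^{1,6}]undec-9-en-3-yl]oxy}silane (C5 exo, 7-nitro endo, silyloxy cis to C10) | [O-][N+](=O)[C@H]1[C@@H]2CC[C@@H](O[Si](CC)(CC)CC)C(C)(C)[C@]2(C=C3C)C[C@H]13 | intermediate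
17 | (3R)-2,2,9-trimethyl-3-(triethylsilyloxy)tricyclo[6.2.1.0^{1,6}]undec-9-en-7-one | O=C1[C@@H]2CC[C@@H](O[Si](CC)(CC)CC)C(C)(C)[C@]2(C=C3C)C[C@H]13 | intermediate
18 | (3R)-6-(hydroxymethyl)-2,2,9-trimethyl-3-(triethylsilyloxy)tricyclo[6.2.1.0^{1,6}]undec-9-en-7-one (CH2OH exo; formed as lithium alkoxide) | OC[C@]12CC[C@@H](O[Si](CC)(CC)CC)C(C)(C)[C@]1(C=C3C)C[C@@H]3C2=O | intermediate
19 | [(3R)-2,2,9-trimethyl-7-oxo-3-(triethylsilyloxy)tricyclo[6.2.1.0^{1,6}]undec-9-en-6-yl]methyl acetate | CC(=O)OC[C@]12CC[C@@H](O[Si](CC)(CC)CC)C(C)(C)[C@]1(C=C3C)C[C@@H]3C2=O | intermediate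
20 | [(3R)-3-hydroxy-2,2,9-trimethyl-7-oxotricyclo[6.2.1.0^{1,6}]undec-9-en-6-yl]methyl acetate (OH axial, cis to C10) | CC(=O)OC[C@]12CC[C@@H](O)C(C)(C)[C@]1(C=C3C)C[C@@H]3C2=O | intermediate
21 | (2,2,9-trimethyl-7-oxotricyclo[6.2.1.0^{1,6}]undeca-3,9-dien-6-yl)methyl acetate (CH2OAc exo) | CC(=O)OC[C@]12CC=CC(C)(C)[C@]1(C=C3C)C[C@@H]3C2=O | intermediate
22 | N-(tert-butyldimethylsilyl)hydrazone of 21 | CC(=O)OC[C@]12CC=CC(C)(C)[C@]1(C=C3C)C[C@@H]3C2=NN[Si](C)(C)C(C)(C)C | intermediate
23 | (7-diazo-2,2,9-trimethyltricyclo[6.2.1.0^{1,6}]undeca-3,9-dien-6-yl)methyl acetate | CC(=O)OC[C@]12CC=CC(C)(C)[C@]1(C=C3C)C[C@@H]3C2=[N+]=[N-] | intermediate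
24 | (10-acetoxy-2,2,9-trimethyltetracyclo[6.2.1.0^{1,6}.0^{7,9}]undec-3-en-6-yl)methyl acetate (C6 CH2OAc and C10 OAc both toward C11) | CC(=O)OC[C@]12CC=CC(C)(C)[C@]13C[C@@H]1[C@H]2[C@]1(C)[C@H]3OC(C)=O | intermediate
25 | (4,10-diacetoxy-3-iodo-2,2,9-trimethyltetracyclo[6.2.1.0^{1,6}.0^{7,9}]undecan-6-yl)methyl acetate (4-OAc and 3-I trans-diaxial, I syn to C10) | CC(=O)OC[C@]12C[C@H](OC(C)=O)[C@@H](I)C(C)(C)[C@]13C[C@@H]1[C@H]2[C@]1(C)[C@H]3OC(C)=O | intermediate
26 | 2-methyl-1,3-dioxolan-2-ylium ion cis-fused at C3–C4 on the face of the CH2OAc group, acetate salt | CC(=O)OC[C@]12C[C@@H]3OC(C)=[O+][C@@H]3C(C)(C)[C@]14C[C@@H]1[C@H]2[C@]1(C)[C@H]4OC(C)=O.CC([O-])=O | intermediate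
27 | (4,10-diacetoxy-3-hydroxy-2,2,9-trimethyltetracyclo[6.2.1.0^{1,6}.0^{7,9}]undecan-6-yl)methyl acetate, CNP0197219.1 (3-OH, 4-OAc and CH2OAc cis on ring A; 10-OAc toward C11) | CC(=O)OC[C@]12C[C@H](OC(C)=O)[C@H](O)C(C)(C)[C@]13C[C@@H]1[C@H]2[C@]1(C)[C@H]3OC(C)=O | target

**Step count and risks**
Total step count: 11. Longest linear sequence: 11 steps (from 1).

Most likely to fail:

Step 5 (Henry/dehydration/cycloaddition cascade). The risks are oligomerisation of the nitroalkene and incomplete face or exo/endo control. The fallback sets out from aldehyde 12 and changes the dienophile: Wittig olefination with Ph3P=CHCHO gives (2E,6R)-7-methyl-7-(3-methylcyclopenta-1,3-dien-1-yl)-6-(triethylsilyloxy)oct-2-enal F1. Its Me2AlCl-promoted intramolecular Diels–Alder reaction at −78 °C gives the endo aldehyde cycloadduct (3R)-2,2,9-trimethyl-3-(triethylsilyloxy)tricyclo[6.2.1.0^{1,6}]undec-9-ene-7-carbaldehyde F2. Aerobic deformylation (Cu(OAc)2, 2,2'-bipyridine, DABCO, O2, DMF) removes the formyl carbon and returns to the route at ketone 17.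

Step 10 (the proposed new cage closure). The risks are direct ion-pair collapse at C7 without rearrangement, or carbene chemistry of 23. The fallback uses known solvolysis chemistry and sets out from ketone 21: NaBH4 in MeOH at 0 °C gives mainly the endo alcohol (7-hydroxy-2,2,9-trimethyltricyclo[6.2.1.0^{1,6}]undeca-3,9-dien-6-yl)methyl acetate F3 (both C7 epimers converge). MsCl/Et3N gives the methanesulfonate F4. Buffered acetolysis (KOAc, AcOH, 100 °C) ionises it with participation of the neighbouring acetate and the C9=C10 π bond, and acetate capture at C10 returns to the route at 24.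

Step 11 (Woodward cis-hydroxyacetoxylation). The risks are attack on the wrong face, the wrong monoacetate, or a methyl shift at C3. The fallback sets out from alkene 24: mCPBA gives the epoxide on the less hindered face syn to C10, F5. Acid-catalysed acetolysis (AcOH, cat. TsOH) opens it trans-diaxially at C4 to the 4-acetoxy-3-hydroxy compound with the C3 hydroxyl on the wrong face, F6. Dess–Martin oxidation gives the 4-acetoxy-3-ketone F7, and NaBH4/CeCl3 at −78 °C, attacking anti to the axial C4 acetate, gives the equatorial C3 alcohol and thus returns to the route at 27.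

**Further compounds**
F1 | step 5 | (2E,6R)-7-methyl-7-(3-methylcyclopenta-1,3-dien-1-yl)-6-(triethylsilyloxy)oct-2-enal | O=C/C=C/CC[C@@H](O[Si](CC)(CC)CC)C(C)(C)C1=CC(C)=CC1
F2 | step 5 | (3R)-2,2,9-trimethyl-3-(triethylsilyloxy)tricyclo[6.2.1.0^{1,6}]undec-9-ene-7-carbaldehyde (CHO endo, C5 exo) | O=C[C@H]1[C@@H]2CC[C@@H](O[Si](CC)(CC)CC)C(C)(C)[C@]2(C=C3C)C[C@H]13
F3 | step 10 | (7-hydroxy-2,2,9-trimethyltricyclo[6.2.1.0^{1,6}]undeca-3,9-dien-6-yl)methyl acetate (OH endo) | CC(=O)OC[C@]12CC=CC(C)(C)[C@]1(C=C3C)C[C@@H]3[C@H]2O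
F4 | step 10 | methanesulfonate of F3 | CC(=O)OC[C@]12CC=CC(C)(C)[C@]1(C=C3C)C[C@@H]3[C@H]2OS(C)(=O)=O
F5 | step 11 | 3,4-epoxide of 24 on the face syn to C10 | CC(=O)OC[C@]12C[C@H]3O[C@H]3C(C)(C)[C@]14C[C@@H]1[C@H]2[C@]1(C)[C@H]4OC(C)=O
F6 | step 11 | C3 epimer of 27 (4-OAc and 3-OH trans-diaxial) | CC(=O)OC[C@]12C[C@H](OC(C)=O)[C@@H](O)C(C)(C)[C@]13C[C@@H]1[C@H]2[C@]1(C)[C@H]3OC(C)=O
F7 | step 11 | (4,10-diacetoxy-2,2,9-trimethyl-3-oxotetracyclo[6.2.1.0^{1,6}.0^{7,9}]undecan-6-yl)methyl acetate | CC(=O)OC[C@]12C[C@H](OC(C)=O)C(=O)C(C)(C)[C@]13C[C@@H]1[C@H]2[C@]1(C)[C@H]3OC(C)=O
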